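**Retrosynthetic overview**
1. Target 27 ← hydrogenolysis of tribenzyl ester 26 ← ring D by 5-exo ketyl–olefin closure (C13–C16) of seco-ketone 25.
2. Ring B (key step): 25 ← intramolecular Mukaiyama–Michael addition of the C6 ester ketene acetal to C8 of the C8=C15–C16 unsaturated ketal (as its oxocarbenium ion) in 22.
3. C9–C10 bond and fragment union: 22 ← Ireland–Claisen rearrangement of ester 19, made from ring A acid 12 and ring C carbinol 17.
4. Ring A acid 12 ← amine-catalysed double Michael annulation of keto ester 4 with enal 8 (ring A closes by intramolecular Michael addition), then C4 methylation; carbinol 17 ← propiophenone 13.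
5. Ring order: A (step 5), C (from the arene, step 11), B (step 15), D (step 16).

Assumption: gibberellane numbering is used for all intermediates (ring A C1–C5/C10, ring B C5/C6/C8–C10, ring C C8/C9/C11–C14, ring D C8/C13–C16; carboxyl carbons C7, C19, C20); α is the face of C20, and the target is read as 3β,16-dihydroxygibberellane-7,19,20-trioic acid with the 16-hydroxyl exo (on the side of the C14 bridge) and the C16 methyl endo.

**Step 1**
Reactants: 1 benzyl acetate; 2 acrolein
Product: 3 benzyl 3-hydroxypent-4-enoate (racemic)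
Conditions: LiN(i-Pr)2, THF, −78 °C; then 2; 1 M HCl
Reagents that add atoms: none
Why: Aldol addition of the lithium ester enolate goes 1,2 to acrolein at low temperature; the carbinol centre is removed in the next step, so no control is needed.

**Step 2**
Reactants: 3 benzyl 3-hydroxypent-4-enoate
Product: 4 benzyl 3-oxopent-4-enoate
Conditions: 2-iodoxybenzoic acid (IBX), EtOAc, 75 °C
Reagents that add atoms: none
Why: Alcohol oxidation of the allylic β-hydroxy ester gives the vinyl β-keto ester (Nazarov-type reagent), which is used at once because it polymerises on standing.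

**Step 3**
Reactants: 5 but-3-enoic acid
Product: 6 benzyl but-3-enoate
Conditions: BnBr, KHCO3, DMF, rt
Reagents that add atoms: benzyl bromide BrCc1ccccc1
Why: Carboxylate O-alkylation under weakly basic conditions esterifies the acid without moving the β,γ-double bond into conjugation.

**Step 4**
Reactants: 6 benzyl but-3-enoate; 7 (E)-but-2-enal
Product: 8 benzyl (3E)-5-oxopent-3-enoate
Conditions: second-generation Hoveyda–Grubbs catalyst RuCl2(H2IMes)(=CH-C6H4-2-O-i-Pr) (2 mol %), CH2Cl2, 40 °C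
Reagents that add atoms: none
Why: Olefin cross-metathesis of a terminal alkene with crotonaldehyde gives the (E)-enal and releases propene.

**Step 5**
Reactants: 4 benzyl 3-oxopent-4-enoate; 8 benzyl (3E)-5-oxopent-3-enoate
Product: 10 benzyl (2S,3R)-2-[2-(benzyloxy)-2-oxoethyl]-3-formyl-6-oxocyclohexane-1-carboxylate (C1 enolisable), via open-chain Michael adduct 9 (not isolated)
Conditions: (R)-α,α-diphenylprolinol trimethylsilyl ether (20 mol %), PhCO2H (20 mol %), toluene, 0 °C → rt
Reagents that add atoms: none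
Why: Organocatalytic iminium–enamine double Michael annulation: the β-keto ester carbon C4 adds to the shielded iminium ion of 8 to set C5 under catalyst control, then the enamine carbon C10 closes ring A by intramolecular (6-endo) Michael addition onto the vinyl ketone, the epimerisable formyl group settling trans to the C5 arm.

**Step 6**
Reactants: 10
Product: 11 benzyl (1S,2S,3R)-2-[2-(benzyloxy)-2-oxoethyl]-3-formyl-1-methyl-6-oxocyclohexane-1-carboxylate
Conditions: MeI, K2CO3, acetone, rt
Reagents that add atoms: iodomethane CI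
Why: C-alkylation of the cyclic β-keto ester enolate puts the methyl group anti to the adjacent C5 arm, so C4 becomes quaternary with the 19-ester cis to that arm.

**Step 7**
Reactants: 11
Product: 12 (1R,2S,3S)-3-[(benzyloxy)carbonyl]-2-[2-(benzyloxy)-2-oxoethyl]-3-methyl-4-oxocyclohexane-1-carboxylic acid
Conditions: NaClO2, NaH2PO4, 2-methylbut-2-ene, t-BuOH–H2O, rt
Reagents that add atoms: sodium chlorite [Na+].[O-]Cl=O
Why: Pinnick oxidation converts the aldehyde to the C20 acid without touching the ketone or the benzyl esters.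

**Step 8**
Reactants: 13 propiophenone
Product: 14 1-phenylpropane-1,2-dione
Conditions: SeO2, 1,4-dioxane–H2O, reflux
Reagents that add atoms: selenium dioxide O=[Se]=O
Why: Riley oxidation of the methylene group next to the aryl ketone gives the 1,2-dione.

**Step 9**
Reactants: 14
Product: 15 2,2-dimethoxy-1-phenylpropan-1-one
Conditions: HC(OMe)3, MeOH, p-TsOH (cat.), rt
Reagents that add atoms: trimethyl orthoformate COC(OC)OC
Why: Acid-catalysed ketalisation picks the more electrophilic, non-conjugated carbonyl and leaves the aryl ketone free.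

**Step 10**
Reactants: 15
Product: 16 (1R)-2,2-dimethoxy-1-phenylpropan-1-ol
Conditions: RuCl[(S,S)-TsDPEN](p-cymene) (1 mol %), HCO2H–Et3N (5:2), rt
Reagents that add atoms: none
Why: Noyori asymmetric transfer hydrogenation of the aryl ketone with the (S,S) catalyst sets the carbinol centre (future C15) as R.

**Step 11**
Reactants: 16
Product: 17 (1R)-1-(cyclohexa-1,4-dien-1-yl)-2,2-dimethoxypropan-1-ol
Conditions: n-BuLi (1 equiv), THF, −78 °C; then Li, NH3(l), t-BuOH, −78 °C; NH4Cl
Reagents that add atoms: none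
Why: Birch reduction of the alkyl-type arene gives the 1-substituted 1,4-diene, the lithium alkoxide protecting the benzylic C–O bond from hydrogenolysis and leaving the carbinol centre untouched.

**Step 12**
Reactants: 12; 17
Product: 18 3-benzyl 1-[(1R)-1-(cyclohexa-1,4-dien-1-yl)-2,2-dimethoxypropyl] (1R,2S,3S)-2-[2-(benzyloxy)-2-oxoethyl]-3-methyl-4-oxocyclohexane-1,3-dicarboxylate
Conditions: EDC·HCl, DMAP, CH2Cl2, 0 °C → rt
Reagents that add atoms: none
Why: Steglich esterification joins the ring A acid and the ring C carbinol through the C20 carboxyl, creating the allyl ester needed for the rearrangement.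

**Step 13**
Reactants: 18
Product: 19 3-benzyl 1-[(1R)-1-(cyclohexa-1,4-dien-1-yl)-2,2-dimethoxypropyl] (1R,2S,3S,4S)-2-[2-(benzyloxy)-2-oxoethyl]-4-hydroxy-3-methylcyclohexane-1,3-dicarboxylate
Conditions: K[(s-Bu)3BH], THF, −78 °C; then H2O
Reagents that add atoms: none
Why: Bulky-hydride ketone reduction attacks C3 equatorially, as with 4,4-disubstituted 3-keto triterpenoids, giving the axial 3β-alcohol trans to the axial 19-ester.

**Step 14**
Reactants: 19
Product: 22 tribenzyl 3β-hydroxy-16,16-dimethoxy-6,8:13,16-disecogibberella-8(15)E,12-diene-7,19,20-trioate (5β-H, 9β-H, 20-ester α), via tris(trimethylsilyl) derivative 20 (not isolated), via rearranged hydroxy acid 21 (not isolated)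
Conditions: LiN(i-Pr)2 (3.5 equiv), Me3SiCl, THF, −78 → 65 °C; MeOH, K2CO3, 0 °C; then BnBr, DMF, rt
Reagents that add atoms: benzyl bromide BrCc1ccccc1
Why: Ireland–Claisen rearrangement forms the C9–C10 bond: the allyl unit attacks the exocyclic C10 ketene acetal anti to the C5 arm (held axial by allylic strain), setting quaternary C10 for the trans A/B fusion, while 1,3-chirality transfer from the (R)-carbinol through the transition state with the ketal group pseudo-equatorial sets C9 and the 8(15)E alkene; brief cold methanolysis removes the silyl groups without touching the benzyl esters, and the acid is re-esterified.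

**Step 15**
Reactants: 22
Product: 25 tribenzyl 3β-hydroxy-16-oxo-13,16-secogibberell-12-ene-7,19,20-trioate, via silyl ketene acetal 23 (not isolated), via methyl enol ether 24 (not isolated)
Conditions: LiN(i-Pr)2 (2.3 equiv), Me3SiCl, THF, −78 °C; then Me3SiOTf (0.2 equiv), CH2Cl2, −78 → −40 °C; 1 M HCl, THF, 0 °C
Reagents that add atoms: water O
Why: Intramolecular Mukaiyama–Michael addition closes ring B: Me3SiOTf ionises the unsaturated ketal to a methoxyallyl cation whose tertiary β-carbon C8 is attacked 5-exo by the C6 ketene acetal from the face of C10 (cis B/C fusion), the 7-ester takes the less hindered 6β orientation trans to C4, and acid work-up unveils the methyl ketone and the 3-OH.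

**Step 16**
Reactants: 25
Product: 26 tribenzyl 3β,16-dihydroxygibberellane-7,19,20-trioate (16-OH exo, anti to C12)
Conditions: SmI2 (3 equiv), HMPA, t-BuOH, THF, 0 °C
Reagents that add atoms: none
Why: Ketyl–olefin radical cyclisation closes ring D 5-exo from the C16 ketyl onto C13; the bridge forces the C13 configuration, and the bulky O–Sm group lies anti to the developing C12 radical, giving the exo hydroxyl with the methyl endo.

**Step 17**
Reactants: 26
Product: 27 3β,16-dihydroxygibberellane-7,19,20-trioic acid (16-OH exo; target)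
Conditions: H2 (1 atm), 10% Pd/C, EtOAc–MeOH, rt
Reagents that add atoms: none
Why: Hydrogenolysis removes the three benzyl esters under neutral conditions that leave both alcohols and all stereocentres untouched.

**Compound list**
1 | benzyl acetate | CC(=O)OCc1ccccc1 | starting material
2 | acrolein | C=CC=O | starting material
3 | benzyl 3-hydroxypent-4-enoate (racemic) | C=CC(O)CC(=O)OCc1ccccc1 | intermediate
4 | benzyl 3-oxopent-4-enoate | C=CC(=O)CC(=O)OCc1ccccc1 | intermediate
5 | but-3-enoic acid | C=CCC(=O)O | starting material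
6 | benzyl but-3-enoate | C=CCC(=O)OCc1ccccc1 | intermediate
7 | (E)-but-2-enal | C/C=C/C=O | starting material
8 | benzyl (3E)-5-oxopent-3-enoate | O=C/C=C/CC(=O)OCc1ccccc1 | intermediate
9 | dibenzyl (3R)-3-(2-oxoethyl)-2-(prop-2-enoyl)pentanedioate (C2 epimers) | C=CC(=O)C(C(=O)OCc1ccccc1)[C@@H](CC(=O)OCc1ccccc1)CC=O | intermediate (not isolated)
10 | benzyl (2S,3R)-2-[2-(benzyloxy)-2-oxoethyl]-3-formyl-6-oxocyclohexane-1-carboxylate | C1(C(=O)OCc2ccccc2)[C@@H](CC(=O)OCc2ccccc2)[C@H](C=O)CCC1=O | intermediate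
11 | benzyl (1S,2S,3R)-2-[2-(benzyloxy)-2-oxoethyl]-3-formyl-1-methyl-6-oxocyclohexane-1-carboxylate | C[C@]1(C(=O)OCc2ccccc2)[C@@H](CC(=O)OCc2ccccc2)[C@H](C=O)CCC1=O | intermediate
12 | (1R,2S,3S)-3-[(benzyloxy)carbonyl]-2-[2-(benzyloxy)-2-oxoethyl]-3-methyl-4-oxocyclohexane-1-carboxylic acid | C[C@]1(C(=O)OCc2ccccc2)[C@@H](CC(=O)OCc2ccccc2)[C@H](C(=O)O)CCC1=O | intermediate
13 | propiophenone | CCC(=O)c1ccccc1 | starting material
14 | 1-phenylpropane-1,2-dione | CC(=O)C(=O)c1ccccc1 | intermediate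
15 | 2,2-dimethoxy-1-phenylpropan-1-one | CC(OC)(OC)C(=O)c1ccccc1 | intermediate
16 | (1R)-2,2-dimethoxy-1-phenylpropan-1-ol | CC(OC)(OC)[C@H](O)c1ccccc1 | intermediate
17 | (1R)-1-(cyclohexa-1,4-dien-1-yl)-2,2-dimethoxypropan-1-ol | CC(OC)(OC)[C@H](O)C1=CCC=CC1 | intermediate
18 | 3-benzyl 1-[(1R)-1-(cyclohexa-1,4-dien-1-yl)-2,2-dimethoxypropyl] (1R,2S,3S)-2-[2-(benzyloxy)-2-oxoethyl]-3-methyl-4-oxocyclohexane-1,3-dicarboxylate | C[C@]1(C(=O)OCc2ccccc2)[C@@H](CC(=O)OCc2ccccc2)[C@H](C(=O)O[C@H](C2=CCC=CC2)C(C)(OC)OC)CCC1=O | intermediate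
19 | 3-benzyl 1-[(1R)-1-(cyclohexa-1,4-dien-1-yl)-2,2-dimethoxypropyl] (1R,2S,3S,4S)-2-[2-(benzyloxy)-2-oxoethyl]-4-hydroxy-3-methylcyclohexane-1,3-dicarboxylate (3β-OH) | C[C@]1(C(=O)OCc2ccccc2)[C@@H](CC(=O)OCc2ccccc2)[C@H](C(=O)O[C@H](C2=CCC=CC2)C(C)(OC)OC)CC[C@@H]1O | intermediate
20 | 3-O-trimethylsilyl ether of 19 with the C20 ester (C10=C20) and the C7 ester (C6=C7) as O-trimethylsilyl ketene acetals | C[C@]1(C(=O)OCc2ccccc2)[C@@H](C=C(O[Si](C)(C)C)OCc2ccccc2)C(=C(O[Si](C)(C)C)O[C@H](C2=CCC=CC2)C(C)(OC)OC)CC[C@@H]1O[Si](C)(C)C | intermediate (not isolated)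
21 | 7,19-dibenzyl 20-hydrogen 3β-hydroxy-16,16-dimethoxy-6,8:13,16-disecogibberella-8(15)E,12-diene-7,19,20-trioate | C[C@]1(C(=O)OCc2ccccc2)[C@@H](CC(=O)OCc2ccccc2)[C@](C(=O)O)([C@@H]2CC=CC/C2=C\C(C)(OC)OC)CC[C@@H]1O | intermediate (not isolated)
22 | tribenzyl 3β-hydroxy-16,16-dimethoxy-6,8:13,16-disecogibberella-8(15)E,12-diene-7,19,20-trioate | C[C@]1(C(=O)OCc2ccccc2)[C@@H](CC(=O)OCc2ccccc2)[C@](C(=O)OCc2ccccc2)([C@@H]2CC=CC/C2=C\C(C)(OC)OC)CC[C@@H]1O | intermediate
23 | 3-O-trimethylsilyl ether of 22 with the C7 ester as its O-trimethylsilyl ketene acetal (C6=C7) | C[C@]1(C(=O)OCc2ccccc2)[C@@H](C=C(O[Si](C)(C)C)OCc2ccccc2)[C@](C(=O)OCc2ccccc2)([C@@H]2CC=CC/C2=C\C(C)(OC)OC)CC[C@@H]1O[Si](C)(C)C | intermediate (not isolated)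
24 | tribenzyl 16-methoxy-3β-(trimethylsilyloxy)-13,16-secogibberella-12,15-diene-7,19,20-trioate | C[C@]1(C(=O)OCc5ccccc5)[C@H]2[C@H](C(=O)OCc5ccccc5)[C@@]3(C=C(C)OC)CC=CC[C@H]3[C@]2(C(=O)OCc5ccccc5)CC[C@@H]1O[Si](C)(C)C | intermediate (not isolated)
25 | tribenzyl 3β-hydroxy-16-oxo-13,16-secogibberell-12-ene-7,19,20-trioate | C[C@]1(C(=O)OCc5ccccc5)[C@H]2[C@H](C(=O)OCc5ccccc5)[C@@]3(CC(C)=O)CC=CC[C@H]3[C@]2(C(=O)OCc5ccccc5)CC[C@@H]1O | intermediate
26 | tribenzyl 3β,16-dihydroxygibberellane-7,19,20-trioate (16-OH exo) | C[C@]1(C(=O)OCc5ccccc5)[C@H]2[C@H](C(=O)OCc5ccccc5)[C@@]34C[C@@H](CC[C@H]3[C@]2(C(=O)OCc5ccccc5)CC[C@@H]1O)[C@](C)(O)C4 | intermediate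
27 | 3β,16-dihydroxygibberellane-7,19,20-trioic acid (16-OH exo) | C[C@]1(C(=O)O)[C@H]2[C@H](C(=O)O)[C@@]34C[C@@H](CC[C@H]3[C@]2(C(=O)O)CC[C@@H]1O)[C@](C)(O)C4 | target

**Step count and risks**
Total steps: 17. Longest linear sequence: 11 steps (1, 2, 5, 6, 7, 12, 13, 14, 15, 16, 17). The ring C branch (8–11) and the enal branch (3, 4) run in parallel.

The three steps most likely to fail:

Step 5 (organocatalytic double Michael annulation). The enal is γ-enolisable and the keto ester polymerises easily, so yield or enantioselectivity may be poor. Fallback, setting out from 4 and 8 and returning at 10: 4 is silylated (t-BuMe2SiOTf, Et3N) to the 2-silyloxy diene benzyl (2Z)-3-[(tert-butyldimethylsilyl)oxy]penta-2,4-dienoate F1. An enantioselective Diels–Alder reaction of F1 with 8 under a chiral oxazaborolidinium catalyst (o-tolyl-CBS oxazaborolidine activated with Tf2NH) gives, with the "para" regiochemistry (C4–C5 and C1–C10 bonds) and trans C5/C10, the cycloadduct benzyl (2S,3R)-2-[2-(benzyloxy)-2-oxoethyl]-6-[(tert-butyldimethylsilyl)oxy]-3-formylcyclohex-5-ene-1-carboxylate F2. Cleaving the silyl enol ether with Bu4NF/AcOH gives 10.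

Step 15 (oxocarbenium Mukaiyama–Michael closure of ring B). 1,2-attack at the ketal carbon or proton loss from the cation may compete. Fallback, setting out from 22 and returning at 25: the C7 ester ketene acetal, made as in step 15, is quenched with N-bromosuccinimide to give the α-bromo ester tribenzyl 6-bromo-3β-hydroxy-16,16-dimethoxy-6,8:13,16-disecogibberella-8(15)E,12-diene-7,19,20-trioate F3. Bu3SnH/AIBN (benzene, 80 °C) then closes ring B by 5-exo radical cyclisation of the C6 radical onto C8, giving the ketal tribenzyl 3β-hydroxy-16,16-dimethoxy-13,16-secogibberell-12-ene-7,19,20-trioate F4. Dilute aqueous HCl hydrolyses the ketal to 25.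

Step 16 (ketyl–olefin closure of ring D onto an unactivated ring alkene). Simple ketone reduction or 6-endo closure may compete. Fallback, setting out from 25 and returning at 26: hydrazine hydrate gives the hydrazone tribenzyl 16-hydrazinylidene-3β-hydroxy-13,16-secogibberell-12-ene-7,19,20-trioate F5. Iodine with tetramethylguanidine (Barton iodination) converts it into the vinyl iodide tribenzyl 3β-hydroxy-16-iodo-13,16-secogibberella-12,16-diene-7,19,20-trioate F6. Bu3SnH/AIBN closes ring D by 5-exo vinyl-radical cyclisation onto C13, giving the exocyclic alkene tribenzyl 3β-hydroxygibberell-16-ene-7,19,20-trioate F7. Mukaiyama hydration (Mn(dpm)3, PhSiH3, O2, i-PrOH) traps the tertiary C16 radical from the exo face and gives 26.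

Further compounds
F1 | step 5 | benzyl (2Z)-3-[(tert-butyldimethylsilyl)oxy]penta-2,4-dienoate | C=C/C(O[Si](C)(C)C(C)(C)C)=C/C(=O)OCc1ccccc1
F2 | step 5 | benzyl (2S,3R)-2-[2-(benzyloxy)-2-oxoethyl]-6-[(tert-butyldimethylsilyl)oxy]-3-formylcyclohex-5-ene-1-carboxylate (C1 epimers) | C1(C(=O)OCc2ccccc2)[C@@H](CC(=O)OCc2ccccc2)[C@H](C=O)CC=C1O[Si](C)(C)C(C)(C)C
F3 | step 15 | tribenzyl 6-bromo-3β-hydroxy-16,16-dimethoxy-6,8:13,16-disecogibberella-8(15)E,12-diene-7,19,20-trioate (C6 epimers) | C[C@]1(C(=O)OCc2ccccc2)[C@@H](C(Br)C(=O)OCc2ccccc2)[C@](C(=O)OCc2ccccc2)([C@@H]2CC=CC/C2=C\C(C)(OC)OC)CC[C@@H]1O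
F4 | step 15 | tribenzyl 3β-hydroxy-16,16-dimethoxy-13,16-secogibberell-12-ene-7,19,20-trioate | C[C@]1(C(=O)OCc5ccccc5)[C@H]2[C@H](C(=O)OCc5ccccc5)[C@@]3(CC(C)(OC)OC)CC=CC[C@H]3[C@]2(C(=O)OCc5ccccc5)CC[C@@H]1O
F5 | step 16 | tribenzyl 16-hydrazinylidene-3β-hydroxy-13,16-secogibberell-12-ene-7,19,20-trioate | C[C@]1(C(=O)OCc5ccccc5)[C@H]2[C@H](C(=O)OCc5ccccc5)[C@@]3(CC(C)=NN)CC=CC[C@H]3[C@]2(C(=O)OCc5ccccc5)CC[C@@H]1O
F6 | step 16 | tribenzyl 3β-hydroxy-16-iodo-13,16-secogibberella-12,16-diene-7,19,20-trioate | C[C@]1(C(=O)OCc5ccccc5)[C@H]2[C@H](C(=O)OCc5ccccc5)[C@@]3(CC(I)=C)CC=CC[C@H]3[C@]2(C(=O)OCc5ccccc5)CC[C@@H]1O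
F7 | step 16 | tribenzyl 3β-hydroxygibberell-16-ene-7,19,20-trioate | C[C@]1(C(=O)OCc5ccccc5)[C@H]2[C@H](C(=O)OCc5ccccc5)[C@@]34C[C@@H](CC[C@H]3[C@]2(C(=O)OCc5ccccc5)CC[C@@H]1O)C(=C)C4
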